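What was left of the substrate, rather than what had formed, opened the meeting, the chair holding that a leftover is best read on a logarithmic scale, in powers of ten.

| flask | substrate | gas phase | catalyst | temperature | remark | time |
|---|---|---|---|---|---|---|
| summer | 0.25 M | 65 mM (held) | 5 mM | 0 °C | run made earlier |  |
| spring | 0.38 M | 65 mM (held) | 5 mM | 15 °C | run made earlier |  |
| grey | 0.50 M | 65 mM (held) | 5.0 mM |  | at 25 °C until 40 min, from then on at 5 °C | 3.0 h |
| amber | 0.50 M | 65 mM (held) | 5.0 mM |  | at 25 °C throughout | 3.0 h |

| run | time / h | product / % | substrate / % |
|---|---|---|---|
| summer | 1.33 | 23.8 | 75.9 |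
| summer | 3.00 | 44.9 | 55.7 |
| summer | 5.00 | 64.0 | 36.5 |
| summer | 6.00 | 69.8 | 30.6 |
| spring | 0.667 | 30.2 | 69.1 |
| spring | 1.33 | 52.7 | 46.8 |
| spring | 2.00 | 68.5 | 31.8 |
| spring | 3.00 | 82.7 | 17.1 |

(scatter of a reading: 0.5 percentage points)

- which of the two ends with the higher amount of product, in percent of the substrate charged ("neither" if they lie within 2 percentage points) (grey / amber / neither)
- product at the end, in percent of the substrate charged, grey
- product at the end, in percent of the substrate charged, amber

The chair proposed to count D, the powers of ten by which substrate has fallen since the charge, and the decade rate d, which is D per hour, 0.0857 h⁻¹ from the last summer reading and 0.256 h⁻¹ from the last spring reading. A second member checked the first readings, which give 0.0900 h⁻¹ and 0.241 h⁻¹, and argued that d is nearly steady within each run, so that with the gas held the fall reads as pseudo-first-order and decades can be added across a change of temperature, while the meeting took it as an assumption that the percent left does not depend on the charge, since the two runs differ in temperature as well as in charge. The chair then took the spring rate as 2.98 times the summer rate and, assuming the same factor per degree, I reckoned 0.530 h⁻¹ at 25 °C and 0.123 h⁻¹ at 5 °C. A third member objected that 25 °C lies outside the runs and that the gas starts undissolved, so both figures may run high. For amber I get 1.59 decades, hence 97.4 % product, and for grey, adding the stretch before 40 min to the stretch after it, 0.641 decades, hence 77.1 % product, so amber ends higher by 20 percentage points.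

The forecast, which said “Both runs fit first order in substrate”, named amber, with 75 % for grey, lower than my figure, and 96 % for amber. The simulation gives amber, with 73.9 % for grey and 96.5 % for amber.

    crystals ⇌ product, rate k1*(cs1 - [product]) while solid is left; crystals form when [product] > cs1 (solubility = 0.290 M, k = 4.00 h⁻¹)
    gas phase ⇌ dissolved gas, rate k2*(csat - [dissolved gas]) (kL = 40.0 h⁻¹)
    substrate + dissolved gas + catalyst → catalyst + product (k = 3700 M⁻² h⁻¹, Ea = 48.0 kJ mol⁻¹)
    (constants at 25 °C)

In amber at 0.576 h, substrate has a half-life of 0.65 h by the reaction, far longer than the half-life of 0.0173 h of the gap of dissolved gas to saturation under transfer. At that moment dissolved gas is made 1.02 times as fast as it is used up, and amber's rest of 3.5 % counts as 1.46 decades. For the repeat of amber at 0 °C, the summer rate 0.0857 h⁻¹ over 3.0 h gives 0.257 decades, or 55.3 % substrate left. That repeat, computed, holds 55 % substrate and 44.6 % product.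

(The earlier runs and the new flask were computed for substances that don't exist; the scatter is artificial.)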